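Start with the easy count: each substitution spends one partner and frees one released group, while capture spends none.

common to all: starting material 0.062 M

| flask | partner | capture agent | remark | time |
|---|---|---|---|---|
| ash | 0.093 M | 0.062 M | the very flask that is asked about, followed so far |  |
| flask | 0.0930 M | 0.0620 M |  | 50 min |
- ash (time / min: starting material / %, first product / %): 1.33: 88, 8; 4.00: 74, 17; 8.00: 57, 8; 10.0: 53, 10; 15.0: 39, 8; 20.0: 39, 7

(scatter of a reading: 2 percentage points)
1. the starting material standing at 50 min, as a percentage of the starting material charged
2. the first product standing at 50 min, as a percentage of the starting material charged
3. the bis adduct standing at 50 min, as a percentage of the starting material charged
4. the triple product standing at 50 min, as a percentage of the starting material charged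
- what was read earlier has a scatter of 2 percentage points, one standard deviation
- what may be going on: starting material + partner -> first product + released group; partner + first product -> bis adduct + released group; partner + bis adduct -> triple product + released group; partner + triple product -> tetra adduct + released group; first product + capture agent -> trapped intermediate

Take the charge as a budget of 1.50 equivalents of partner per starting material. Then name the partner cost: partner spent per starting material consumed. Together, with the cost held fixed, they give a floor for the fraction of starting material left:

floor = one minus budget over cost

Weigh the inputs first. The budget comes from the charges, so it is sharp. The cost is soft and matters: a cost of 2 would put the floor at 25.0%. The first-product readings do not enter. The cost rests on the late slope of starting material, and those readings carry the scatter of 2 percentage points.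

Now reckon it. The pseudo-first-order loss constant of starting material follows partner, so compare its two values:

early, to 4.00 min: 0.0753 /min
late, 8.00 min to 20.0 min: 0.0316 /min
partner spent: 0.870 equivalents
starting material consumed: 52.9%
cost: 1.65

This cost, read from the ash run, is more than the budget, so I take partner as the limiting reagent, and the floor reckons to 8.86%. Integrating toward that floor, I expect 24.1% starting material at 50 min.

The forecast gives 16%, less than mine, with 4% first product, 12% bis adduct and 4% triple product, noting that “Partner is only 1.5 equiv and runs down”.

The flask gives 20.8% starting material, 2.09% first product, 11.2% bis adduct and 8.08% triple product.

    starting material + partner → first product + released group (k = 0.930 /M/min)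
    partner + first product → bis adduct + released group (k = 2.10 /M/min)
    partner + bis adduct → triple product + released group (k = 0.980 /M/min)
    partner + triple product → tetra adduct + released group (k = 1.20 /M/min)
    first product + capture agent → trapped intermediate (k = 3.70 /M/min)

In this flask half of the first substitution's turnover up to the asked time was done by 7.24 min and half of capture's by 11.7 min, while partner fell from 73.2% of its charge at 5.00 min to 12.8% at 50.0 min. At 50.0 min the released group in this flask, 0.0811 M, against the starting material consumed by then gives a cost of 1.65, beside the 1.65 read from the slopes of the ash run.

In the flask with 0.23 M of partner, the budget is 3.71 equivalents, which at the carried cost pays for 2.25 times the starting material, so no floor is reckoned. In that flask 1.02% starting material and 26.3% of the partner charge stand at 50.0 min, and the cost there is 2.76, more than the carried 1.65.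

Readings and results stem from a simulated flask on assumed constants.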